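Ring C is cut at C3–C4 and O1–C2. The array C4–C4a–C8a–O1 is the formyl group and ortho hydroxyl of a ring-A salicylaldehyde, and C2–C3, carrying ring B, is the amine-bearing carbon and the nucleophilic carbon of an arylacetaldehyde enamine. In one neutral operation the enamine carbon adds to the aldehyde and the phenol closes on the iminium carbon, giving a 2-morpholinoisoflavan-4-ol that is later oxidised and aromatised. The precursors are a bis-silylated 3-prenylsalicylaldehyde whose only free hydroxyl lies beside the prenyl group, which fixes prenyl at C8, and the morpholine enamine of a silylated chromen-8-ylacetaldehyde.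

Key step: step 10

Remarks on the chemistry:
- TBS = tert-butyldimethylsilyl, TIPS = triisopropylsilyl, prenyl = 3-methylbut-2-en-1-yl, DBU = 1,8-diazabicyclo[5.4.0]undec-7-ene.
- All three phenols are carried as silyl ethers, so the final unmasking needs fluoride only. An acetal on the ring-B phenol would call for acid at the end, in the presence of a prenyl group ortho to a free phenol, which is prone to cyclise to a chroman.
- Assumption: the key-step product is a racemate, drawn as the 2,3-trans-3,4-trans isomer expected to predominate; its three stereocentres all become trigonal one step later, so its configuration is immaterial. The target has no stereocentre.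

Step 1
Reactants: 1 phloroglucinol (benzene-1,3,5-triol); 2 prenyl bromide (1-bromo-3-methylbut-2-ene)
Product: 3 2-prenylphloroglucinol [2-(3-methylbut-2-en-1-yl)benzene-1,3,5-triol]
Conditions: DBU, THF, 0 °C → rt (1 in threefold excess)
Reagents that add atoms: none
Why: Base-mediated C-allylation of the ambident phloroglucinol anion, which reacts on carbon through its keto tautomer; the three ring carbons are equivalent, so only the degree of alkylation has to be held back, which the excess of 1 should do.

Step 2
Reactants: 3 2-prenylphloroglucinol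
Product: 4 3,5-bis(tert-butyldimethylsilyloxy)-2-prenylphenol
Conditions: TBSCl (2.05 equiv), imidazole, DMF, −20 → 0 °C
Reagents that add atoms: tert-butyldimethylsilyl chloride, CC(C)(C)[Si](C)(C)Cl
Why: Sterically controlled phenol silylation, in which the hydroxyl para to the prenyl group should react first, the second silyl group goes to either of the two equivalent hindered hydroxyls and a third is slowed by buttressing, so every bis-ether that carries silicon on the para oxygen is the same compound 4.

Step 3
Reactants: 4 3,5-bis(tert-butyldimethylsilyloxy)-2-prenylphenol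
Product: 6 ring-A salicylaldehyde 4,6-bis(tert-butyldimethylsilyloxy)-2-hydroxy-3-prenylbenzaldehyde, via salicyl alcohol 5 (not isolated)
Conditions: MgCl2, Et3N, (CH2O)n, THF, reflux
Reagents that add atoms: paraformaldehyde (formaldehyde), C=O
Why: Casnati–Skattebøl ortho-formylation, in which the magnesium phenoxide delivers formaldehyde to the only free carbon ortho to the single free hydroxyl and a second formaldehyde oxidises the salicyl alcohol 5 by Oppenauer-type hydride transfer; the hydroxyl left free in 6 is therefore the one beside the prenyl group.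

Step 4
Reactants: 7 2,4-dihydroxybenzaldehyde
Product: 8 2-hydroxy-4-(triisopropylsilyloxy)benzaldehyde
Conditions: TIPSCl (1.05 equiv), imidazole, CH2Cl2, 0 °C
Reagents that add atoms: triisopropylsilyl chloride, CC(C)[Si](Cl)(C(C)C)C(C)C
Why: Selective phenol silylation, since the 4-hydroxyl is the more acidic and is free, whereas the 2-hydroxyl is deactivated by its hydrogen bond to the formyl group.

Step 5
Reactants: 8 2-hydroxy-4-(triisopropylsilyloxy)benzaldehyde; 9 3-chloro-3-methylbut-1-yne
Product: 10 2-[(2-methylbut-3-yn-2-yl)oxy]-4-(triisopropylsilyloxy)benzaldehyde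
Conditions: DBU, CuCl2·2H2O (1 mol %), MeCN, 0 °C
Reagents that add atoms: none
Why: Copper-catalysed propargylic etherification (substitution through a copper acetylide-derived electrophile), which suits acidic phenoxides and tertiary propargylic chlorides where a direct SN2 reaction is impossible; the non-nucleophilic base should leave the aryl silyl ether alone.

Step 6
Reactants: 10 2-[(2-methylbut-3-yn-2-yl)oxy]-4-(triisopropylsilyloxy)benzaldehyde
Product: 12 2,2-dimethyl-5-(triisopropylsilyloxy)-2H-chromene-8-carbaldehyde, via allenylphenol 11 (not isolated)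
Conditions: PhNEt2, 180 °C
Reagents that add atoms: none
Why: Aromatic propargyl Claisen rearrangement to C3, the only ortho carbon that can rearomatise, followed by 1,5-hydrogen shift and oxa-6π electrocyclisation of the allenylphenol 11, which closes the dimethylpyran on the oxygen ortho to the formyl group and so places the aldehyde at C8 and the silyloxy group at C5.

Step 7
Reactants: 12 2,2-dimethyl-5-(triisopropylsilyloxy)-2H-chromene-8-carbaldehyde
Product: 13 8-(2-methoxyethenyl)-2,2-dimethyl-5-(triisopropylsilyloxy)-2H-chromene (E/Z mixture)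
Conditions: Ph3P(CH2OMe)Cl, KOtBu, THF, 0 °C → rt (ylide preformed)
Reagents that add atoms: (methoxymethyl)triphenylphosphonium chloride, COC[P+](c1ccccc1)(c1ccccc1)c1ccccc1.[Cl-]
Why: Wittig olefination with the methoxymethylene ylide, the standard one-carbon homologation of an aryl aldehyde; the alkene geometry does not matter because both isomers give the same aldehyde in step 8.

Step 8
Reactants: 13 8-(2-methoxyethenyl)-2,2-dimethyl-5-(triisopropylsilyloxy)-2H-chromene
Product: 14 2-[2,2-dimethyl-5-(triisopropylsilyloxy)-2H-chromen-8-yl]acetaldehyde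
Conditions: 2 M aq. HCl, THF, 40 °C; used at once
Reagents that add atoms: water, O
Why: Acid-catalysed enol ether hydrolysis (C-protonation, hydration of the oxocarbenium ion, loss of methanol); dilute acid at mild temperature should spare the aryl silyl ether and the chromene.

Step 9
Reactants: 14 2-[2,2-dimethyl-5-(triisopropylsilyloxy)-2H-chromen-8-yl]acetaldehyde
Product: 15 4-[(E)-2-[2,2-dimethyl-5-(triisopropylsilyloxy)-2H-chromen-8-yl]ethenyl]morpholine
Conditions: morpholine (1.5 equiv), 4 Å MS, toluene, rt; filtered, evaporated, used crude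
Reagents that add atoms: morpholine, C1COCCN1
Why: Condensation of an aldehyde with a secondary amine to the enamine with removal of water; conjugation with the aryl ring and avoidance of allylic strain should give the E isomer under thermodynamic control.

Step 10
Reactants: 6 4,6-bis(tert-butyldimethylsilyloxy)-2-hydroxy-3-prenylbenzaldehyde; 15 4-[(E)-2-[2,2-dimethyl-5-(triisopropylsilyloxy)-2H-chromen-8-yl]ethenyl]morpholine
Product: 16 rac-(2R,3R,4R)-5,7-bis(tert-butyldimethylsilyloxy)-3-[2,2-dimethyl-5-(triisopropylsilyloxy)-2H-chromen-8-yl]-2-(morpholin-4-yl)-8-prenylchroman-4-ol (2,3-trans-3,4-trans)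
Conditions: toluene, 4 Å MS, argon, rt → 45 °C (15 in slight excess); crude product taken on
Reagents that add atoms: none
Why: Enamine aldol addition followed by N,O-acetal formation, a known condensation of salicylaldehydes with aldehyde enamines: the formyl group of 6, activated by the hydrogen bond from the ortho hydroxyl, is attacked by the β-carbon of 15 (C3–C4), and after proton transfer the phenoxide captures the iminium carbon (O1–C2). Ring C closes in a 6-exo-trig mode. C3 and C4 are set in the hydrogen-bonded addition step and C2 in the reversible acetalisation, so thermodynamic control should favour the all-equatorial 2,3-trans-3,4-trans isomer; none of the three centres survives step 11, so any mixture is usable. The step needs attack through carbon and not nitrogen, which the tertiary enamine nitrogen ensures, and closure through the oxygen beside the prenyl group, which is secured because that is the only free phenol in 6. The neutral, dry conditions should leave the silyl ethers, the prenyl group and the chromene untouched.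

Step 11
Reactants: 16 rac-(2R,3R,4R)-5,7-bis(tert-butyldimethylsilyloxy)-3-[2,2-dimethyl-5-(triisopropylsilyloxy)-2H-chromen-8-yl]-2-(morpholin-4-yl)-8-prenylchroman-4-ol
Product: 18 5,7-bis(tert-butyldimethylsilyloxy)-3-[2,2-dimethyl-5-(triisopropylsilyloxy)-2H-chromen-8-yl]-8-prenyl-4H-chromen-4-one, via 2-morpholinoisoflavanone 17 (not isolated)
Conditions: MnO2, CH2Cl2, rt; filter; AcOH, CH2Cl2, rt
Reagents that add atoms: none
Why: MnO2 oxidation of the benzylic carbinol gives the β-amino ketone 17, whose C3 hydrogen is benzylic and α to the carbonyl, so acid-assisted β-elimination of morpholine (through the N-protonated N,O-acetal) forms the C2=C3 bond of the chromone; the acetic acid also ties up the liberated amine.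

Step 12
Reactants: 18 5,7-bis(tert-butyldimethylsilyloxy)-3-[2,2-dimethyl-5-(triisopropylsilyloxy)-2H-chromen-8-yl]-8-prenyl-4H-chromen-4-one
Product: 19 target 5,7-dihydroxy-3-(5-hydroxy-2,2-dimethyl-2H-chromen-8-yl)-8-(3-methylbut-2-en-1-yl)-4H-chromen-4-one
Conditions: n-Bu4NF (3.5 equiv), AcOH (3.5 equiv), THF, 0 °C
Reagents that add atoms: none
Why: Fluoride-mediated cleavage of the three aryl silyl ethers, driven by Si–F bond formation and buffered with acetic acid so that neither strong base nor acid meets the chromone, the prenyl group or the chromene.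

Compound list
1 | phloroglucinol (benzene-1,3,5-triol) | Oc1cc(O)cc(O)c1 | starting material
2 | prenyl bromide (1-bromo-3-methylbut-2-ene) | CC(C)=CCBr | starting material
3 | 2-prenylphloroglucinol, 2-(3-methylbut-2-en-1-yl)benzene-1,3,5-triol | CC(C)=CCc1c(O)cc(O)cc1O | intermediate
4 | 3,5-bis(tert-butyldimethylsilyloxy)-2-prenylphenol | CC(C)=CCc1c(O)cc(O[Si](C)(C)C(C)(C)C)cc1O[Si](C)(C)C(C)(C)C | intermediate
5 | 3,5-bis(tert-butyldimethylsilyloxy)-2-(hydroxymethyl)-6-prenylphenol (salicyl alcohol, formed in the flask as its magnesium salt, not isolated) | CC(C)=CCc1c(O)c(CO)c(O[Si](C)(C)C(C)(C)C)cc1O[Si](C)(C)C(C)(C)C | intermediate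
6 | 4,6-bis(tert-butyldimethylsilyloxy)-2-hydroxy-3-prenylbenzaldehyde | CC(C)=CCc1c(O)c(C=O)c(O[Si](C)(C)C(C)(C)C)cc1O[Si](C)(C)C(C)(C)C | intermediate
7 | 2,4-dihydroxybenzaldehyde | O=Cc1ccc(O)cc1O | starting material
8 | 2-hydroxy-4-(triisopropylsilyloxy)benzaldehyde | CC(C)[Si](Oc1ccc(C=O)c(O)c1)(C(C)C)C(C)C | intermediate
9 | 3-chloro-3-methylbut-1-yne | C#CC(C)(C)Cl | starting material
10 | 2-[(2-methylbut-3-yn-2-yl)oxy]-4-(triisopropylsilyloxy)benzaldehyde | C#CC(C)(C)Oc1cc(O[Si](C(C)C)(C(C)C)C(C)C)ccc1C=O | intermediate
11 | 2-hydroxy-3-(3-methylbuta-1,2-dien-1-yl)-4-(triisopropylsilyloxy)benzaldehyde (allenylphenol, not isolated) | CC(C)=C=Cc1c(O)c(C=O)ccc1O[Si](C(C)C)(C(C)C)C(C)C | intermediate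
12 | 2,2-dimethyl-5-(triisopropylsilyloxy)-2H-chromene-8-carbaldehyde | CC(C)[Si](Oc1ccc(C=O)c2c1C=CC(C)(C)O2)(C(C)C)C(C)C | intermediate
13 | 8-(2-methoxyethenyl)-2,2-dimethyl-5-(triisopropylsilyloxy)-2H-chromene, E/Z mixture | COC=Cc1ccc(O[Si](C(C)C)(C(C)C)C(C)C)c2c1OC(C)(C)C=C2 | intermediate
14 | 2-[2,2-dimethyl-5-(triisopropylsilyloxy)-2H-chromen-8-yl]acetaldehyde | O=CCc1ccc(O[Si](C(C)C)(C(C)C)C(C)C)c2c1OC(C)(C)C=C2 | intermediate
15 | 4-[(E)-2-[2,2-dimethyl-5-(triisopropylsilyloxy)-2H-chromen-8-yl]ethenyl]morpholine | CC(C)[Si](Oc1ccc(/C=C/N2CCOCC2)c2c1C=CC(C)(C)O2)(C(C)C)C(C)C | intermediate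
16 | rac-(2R,3R,4R)-5,7-bis(tert-butyldimethylsilyloxy)-3-[2,2-dimethyl-5-(triisopropylsilyloxy)-2H-chromen-8-yl]-2-(morpholin-4-yl)-8-prenylchroman-4-ol, 2,3-trans-3,4-trans, one enantiomer drawn | CC(C)=CCc1c(O[Si](C)(C)C(C)(C)C)cc(O[Si](C)(C)C(C)(C)C)c2c1O[C@@H](N1CCOCC1)[C@H](c1ccc(O[Si](C(C)C)(C(C)C)C(C)C)c3c1OC(C)(C)C=C3)[C@H]2O | intermediate
17 | rac-(2R,3S)-5,7-bis(tert-butyldimethylsilyloxy)-3-[2,2-dimethyl-5-(triisopropylsilyloxy)-2H-chromen-8-yl]-2-(morpholin-4-yl)-8-prenylchroman-4-one, 2,3-trans, one enantiomer drawn (not isolated) | CC(C)=CCc1c(O[Si](C)(C)C(C)(C)C)cc(O[Si](C)(C)C(C)(C)C)c2c1O[C@@H](N1CCOCC1)[C@H](c1ccc(O[Si](C(C)C)(C(C)C)C(C)C)c3c1OC(C)(C)C=C3)C2=O | intermediate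
18 | 5,7-bis(tert-butyldimethylsilyloxy)-3-[2,2-dimethyl-5-(triisopropylsilyloxy)-2H-chromen-8-yl]-8-prenyl-4H-chromen-4-one | CC(C)=CCc1c(O[Si](C)(C)C(C)(C)C)cc(O[Si](C)(C)C(C)(C)C)c2c(=O)c(-c3ccc(O[Si](C(C)C)(C(C)C)C(C)C)c4c3OC(C)(C)C=C4)coc12 | intermediate
19 | 5,7-dihydroxy-3-(5-hydroxy-2,2-dimethyl-2H-chromen-8-yl)-8-(3-methylbut-2-en-1-yl)-4H-chromen-4-one (CNP0246833.0, achiral) | CC(C)=CCc1c(O)cc(O)c2c(=O)c(-c3ccc(O)c4c3OC(C)(C)C=C4)coc12 | target

Total step count: 12.
Longest linear sequence: 9 steps (steps 4 to 12, from 2,4-dihydroxybenzaldehyde 7); the ring-A branch (steps 1 to 3) joins at step 10.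

Steps most likely to fail

1. Step 10. The addition may stall or run backwards: the formyl group of 6 is deactivated by two donor oxygens and by chelation and is crowded by the ortho silyloxy group, so retro-addition, enamine hydrolysis or enamine self-condensation may outrun ring closure. The fallback sets out from 12 and 6 and comes back to the route at 18, forming the C3–C4 bond irreversibly with a carbanion and adding C2 afterwards. NaBH4 reduction of 12 should give [2,2-dimethyl-5-(triisopropylsilyloxy)-2H-chromen-8-yl]methanol F1. MsCl, Et3N and LiCl in THF should convert it into 8-(chloromethyl)-2,2-dimethyl-5-(triisopropylsilyloxy)-2H-chromene F2. Magnesium in THF at 0 °C should give the benzylmagnesium chloride F3, used in solution. Its addition to 6, first deprotonated at the phenol with NaH, should give the racemic carbinol 1-[4,6-bis(tert-butyldimethylsilyloxy)-2-hydroxy-3-prenylphenyl]-2-[2,2-dimethyl-5-(triisopropylsilyloxy)-2H-chromen-8-yl]ethan-1-ol F4. MnO2 should oxidise the benzylic alcohol to the 2-hydroxydeoxybenzoin F5. Heating F5 with N,N-dimethylformamide dimethyl acetal in toluene should give the enaminone F6, which should cyclise through the free phenol with loss of dimethylamine to 18.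

2. Step 2. The degree and site of silylation may be poorly controlled: under- and over-silylation, or silylation of both hindered hydroxyls, which would carry material into the isomeric 6-prenyl series. The fallback sets out from 2 and comes back at 6, with the formyl group present from the start so that chelation limits the silylation. Commercial 2,4,6-trihydroxybenzaldehyde F7 should be C-prenylated with 2 (aqueous KOH, 0 °C) to 2,4,6-trihydroxy-3-prenylbenzaldehyde F8; its two free ring carbons are equivalent, so only one C-prenyl product is possible. TBSCl (2 equiv) and imidazole should then silylate the unchelated 4-hydroxyl and the less hindered of the two ortho hydroxyls. The hydroxyl wedged between formyl and prenyl, held in the hydrogen bond, should stay free, giving 6.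

3. Step 5. O-alkylation of the chelated, ortho-substituted phenoxide may be slow, so that elimination or hydrolysis of the tertiary propargylic chloride, or base-induced loss of the silyl group, takes over. The fallback sets out from 8 and comes back at 12 without a propargyl ether. Heating 8 with 1,1-diethoxy-3-methylbut-2-ene and 3-picoline in xylene at 140 °C (pyridine-mediated chromenylation: C-alkylation at the free carbon ortho to the phenol, then electrocyclic ring closure through that phenol oxygen) should give 12 directly. It makes no new compound (F0).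

Further compounds
F1 | step 10 | [2,2-dimethyl-5-(triisopropylsilyloxy)-2H-chromen-8-yl]methanol | OCc1ccc(O[Si](C(C)C)(C(C)C)C(C)C)c2c1OC(C)(C)C=C2
F2 | step 10 | 8-(chloromethyl)-2,2-dimethyl-5-(triisopropylsilyloxy)-2H-chromene | ClCc1ccc(O[Si](C(C)C)(C(C)C)C(C)C)c2c1OC(C)(C)C=C2
F3 | step 10 | {[2,2-dimethyl-5-(triisopropylsilyloxy)-2H-chromen-8-yl]methyl}magnesium chloride (not isolated) | Cl[Mg]Cc1ccc(O[Si](C(C)C)(C(C)C)C(C)C)c2c1OC(C)(C)C=C2
F4 | step 10 | 1-[4,6-bis(tert-butyldimethylsilyloxy)-2-hydroxy-3-prenylphenyl]-2-[2,2-dimethyl-5-(triisopropylsilyloxy)-2H-chromen-8-yl]ethan-1-ol, racemic | CC(C)=CCc1c(O)c(C(O)Cc2ccc(O[Si](C(C)C)(C(C)C)C(C)C)c3c2OC(C)(C)C=C3)c(O[Si](C)(C)C(C)(C)C)cc1O[Si](C)(C)C(C)(C)C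
F5 | step 10 | 1-[4,6-bis(tert-butyldimethylsilyloxy)-2-hydroxy-3-prenylphenyl]-2-[2,2-dimethyl-5-(triisopropylsilyloxy)-2H-chromen-8-yl]ethan-1-one | CC(C)=CCc1c(O)c(C(=O)Cc2ccc(O[Si](C(C)C)(C(C)C)C(C)C)c3c2OC(C)(C)C=C3)c(O[Si](C)(C)C(C)(C)C)cc1O[Si](C)(C)C(C)(C)C
F6 | step 10 | 1-[4,6-bis(tert-butyldimethylsilyloxy)-2-hydroxy-3-prenylphenyl]-3-(dimethylamino)-2-[2,2-dimethyl-5-(triisopropylsilyloxy)-2H-chromen-8-yl]prop-2-en-1-one (not isolated, alkene geometry not defined) | CN(C)C=C(C(=O)c1c(O)c(CC=C(C)C)c(O[Si](C)(C)C(C)(C)C)cc1O[Si](C)(C)C(C)(C)C)c1ccc(O[Si](C(C)C)(C(C)C)C(C)C)c2c1OC(C)(C)C=C2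
F7 | step 2 | 2,4,6-trihydroxybenzaldehyde | O=Cc1c(O)cc(O)cc1O
F8 | step 2 | 2,4,6-trihydroxy-3-prenylbenzaldehyde | CC(C)=CCc1c(O)cc(O)c(C=O)c1O
F0 | step 5 | none | none
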